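**Plan**
- Retrosynthesis: the two aryl–indole bonds (C5–C3' and C8–C3'') are cut first, then the pyran ring at C8a–O1, C4a–C4 and O1–C2, leading back to an aryne across C4a/C8a and 3-methylbut-2-enal.
- Enabling feature: C8a (bearing O1) and C4a (bearing C4) are neighbouring carbons of the benzene ring, so a C4a≡C8a aryne can take up the oxygen and the carbon of the enal carbonyl. A chlorine at C5, next to C4a, steers oxygen to C8a and later serves as a coupling handle.
- Forward: 2-chloroisovanillin → MOM ether → Dakin phenol → ortho-bromide → retro-Brook/triflation to the silyl triflate; the aryne–enal annulation then closes the pyran ring, the only ring formed.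
- C8 is then lithiated and iodinated, both indoles are attached in one twofold Suzuki coupling, and the sulfonyl and MOM groups are removed.
- Stereochemistry: the target has no stereocentre, and its C3=C4 bond is endocyclic, so nothing needs control.

Key step: step 5

Remark: 2-chloro-3-hydroxy-4-methoxybenzaldehyde, 3-methylbut-2-enal and 1-(phenylsulfonyl)indol-3-ylboronic acid are taken as catalogue compounds; chlorine is chosen as the C5 halogen because it survives both butyllithium steps and polarises the aryne more strongly than bromine.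

**Route**

Step 1
Reactants: 1 2-chloro-3-hydroxy-4-methoxybenzaldehyde
Product: 2 2-chloro-4-methoxy-3-(methoxymethoxy)benzaldehyde
Conditions: MOMCl, i-Pr2NEt, CH2Cl2, 0 °C → rt
Reagents that add atoms: chloromethyl methyl ether (MOMCl), COCCl
Why: Williamson-type O-alkylation of the phenol with the reactive chloromethyl ether should give the base-stable MOM acetal, which is meant to last until the final acidolysis.

Step 2
Reactants: 2 2-chloro-4-methoxy-3-(methoxymethoxy)benzaldehyde
Product: 4 2-chloro-4-methoxy-3-(methoxymethoxy)phenol, via aryl formate 3 (not isolated)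
Conditions: mCPBA, CH2Cl2, rt; then K2CO3 (cat.), MeOH, rt
Reagents that add atoms: meta-chloroperoxybenzoic acid (mCPBA), O=C(OO)c1cccc(Cl)c1
Why: Baeyer–Villiger (Dakin-type) oxidation, in which the aryl group, made migratory by the para methoxy group, shifts to oxygen to give formate 3, which carbonate-catalysed methanolysis should convert into the phenol.

Step 3
Reactants: 4 2-chloro-4-methoxy-3-(methoxymethoxy)phenol
Product: 5 6-bromo-2-chloro-4-methoxy-3-(methoxymethoxy)phenol
Conditions: NBS (1.0 equiv), i-Pr2NH (cat.), CH2Cl2, 0 °C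
Reagents that add atoms: N-bromosuccinimide (NBS), O=C1CCC(=O)N1Br
Why: Amine-catalysed electrophilic aromatic bromination should go to C6, the only open position ortho to the free hydroxyl and para to the MOM ether, since the other free site is meta to the hydroxyl.

Step 4
Reactants: 5 6-bromo-2-chloro-4-methoxy-3-(methoxymethoxy)phenol
Product: 9 2-chloro-4-methoxy-3-(methoxymethoxy)-6-(trimethylsilyl)phenyl trifluoromethanesulfonate, via aryl trimethylsilyl ether 6 (not isolated), via aryllithium 7 (not isolated), via lithium silylphenoxide 8 (not isolated)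
Conditions: HMDS, THF, 65 °C, then evaporation; n-BuLi, THF, −78 °C; Tf2O, −78 °C → rt
Reagents that add atoms: hexamethyldisilazane (HMDS), C[Si](C)(C)N[Si](C)(C)C; trifluoromethanesulfonic anhydride (Tf2O), O=S(=O)(OS(=O)(=O)C(F)(F)F)C(F)(F)F
Why: O-silylation, bromine–lithium exchange (the aryl chloride is inert to n-BuLi at −78 °C), 1,3 O→C silyl shift (retro-Brook rearrangement) and O-triflation of the lithium phenoxide make up the standard one-pot route to 2-(trimethylsilyl)aryl triflates.

Step 5
Reactants: 9 2-chloro-4-methoxy-3-(methoxymethoxy)-6-(trimethylsilyl)phenyl trifluoromethanesulfonate; 10 3-methylbut-2-enal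
Product: 14 5-chloro-7-methoxy-6-(methoxymethoxy)-2,2-dimethyl-2H-chromene, via aryne 11 (not isolated), via benzoxete 12 (not isolated), via ortho-quinone methide 13 (not isolated)
Conditions: CsF (3 equiv), 10 (5 equiv), MeCN, 50 °C, slow addition of 9
Reagents that add atoms: none
Why: Fluoride removes the silyl group and the aryl anion expels the neighbouring triflate to give the 3-chloroaryne 11; the enal oxygen adds to its C8a while the aryl anion developing at C4a, held by the inductive pull of the adjacent C5–Cl bond, closes onto the carbonyl carbon, so the four-membered benzoxete 12 arises by a stepwise polar [2+2] closure. Thermal four-electron opening of 12 gives the ortho-quinone methide 13, whose exocyclic geometry equilibrates, and the 1-oxatriene then closes the six-membered pyran ring by thermal disrotatory oxa-6π electrocyclisation (O1–C2 bond), restoring the benzene ring. The closest known reaction type is the fluoride-induced annulation of 2-(trimethylsilyl)aryl triflates with α,β-unsaturated aldehydes to 2H-chromenes. No stereocentre survives: the benzoxete CH is lost on ring opening, C2 bears two methyl groups and the C3=C4 bond is endocyclic. The step needs regioselective carbonyl addition (O to C8a, C to C4a), which the chlorine next to C4a should secure through aryne distortion while the two alkoxy groups sit symmetrically about the aryne and cancel; excess enal and slow release of the aryne hold back 2:1 aryne adducts.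

Step 6
Reactants: 14 5-chloro-7-methoxy-6-(methoxymethoxy)-2,2-dimethyl-2H-chromene
Product: 16 5-chloro-8-iodo-7-methoxy-6-(methoxymethoxy)-2,2-dimethyl-2H-chromene, via 8-lithiochromene 15 (not isolated)
Conditions: n-BuLi, TMEDA, THF, −20 °C; then I2, −78 °C → rt
Reagents that add atoms: iodine, II
Why: Directed ortho-metalation should occur at C8–H, the only aromatic hydrogen, flanked by the ring oxygen and the methoxy group; the aryl chloride has no ortho hydrogen and does not exchange with n-BuLi, and iodine traps the aryllithium 15.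

Step 7
Reactants: 16 5-chloro-8-iodo-7-methoxy-6-(methoxymethoxy)-2,2-dimethyl-2H-chromene; 17 1-(phenylsulfonyl)indol-3-ylboronic acid
Product: 19 3,3'-[7-methoxy-6-(methoxymethoxy)-2,2-dimethyl-2H-chromene-5,8-diyl]bis[1-(phenylsulfonyl)-1H-indole], via 8-indolyl 5-chloride 18 (not isolated)
Conditions: 17 (3.5 equiv), Pd(OAc)2 (10 mol%), SPhos (20 mol%), K3PO4, toluene/H2O (10:1), 100 °C
Reagents that add atoms: none
Why: Twofold Suzuki–Miyaura coupling, in which the C8 iodide should react first to give 18 and the dialkylbiarylphosphine SPhos should let zerovalent palladium insert into the hindered, electron-rich C5–Cl bond, so that one excess of 17 installs both indoles.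

Step 8
Reactants: 19 3,3'-[7-methoxy-6-(methoxymethoxy)-2,2-dimethyl-2H-chromene-5,8-diyl]bis[1-(phenylsulfonyl)-1H-indole]
Product: 20 3,3'-[7-methoxy-6-(methoxymethoxy)-2,2-dimethyl-2H-chromene-5,8-diyl]bis(1H-indole)
Conditions: KOH, 1,4-dioxane/H2O (4:1), 90 °C
Reagents that add atoms: none
Why: Nucleophilic cleavage of the N-sulfonylindoles by hydroxide at sulfur should release the stabilised indolide anions, while the MOM acetal and the chromene are inert to base.

Step 9
Reactants: 20 3,3'-[7-methoxy-6-(methoxymethoxy)-2,2-dimethyl-2H-chromene-5,8-diyl]bis(1H-indole)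
Product: 21 kumbicin C [5,8-di(1H-indol-3-yl)-7-methoxy-2,2-dimethyl-2H-chromen-6-ol]
Conditions: HCl (3 M aq.), MeOH/THF, 40 °C, argon
Reagents that add atoms: none
Why: Acid-catalysed acetal exchange with methanol (MOM ether cleavage) should free the C6 phenol under conditions mild enough for the 3-arylindoles and the chromene double bond.

**Compound list**

1 | 2-chloro-3-hydroxy-4-methoxybenzaldehyde (2-chloroisovanillin) | COc1ccc(C=O)c(Cl)c1O | starting material
2 | 2-chloro-4-methoxy-3-(methoxymethoxy)benzaldehyde | COCOc1c(OC)ccc(C=O)c1Cl | intermediate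
3 | 2-chloro-4-methoxy-3-(methoxymethoxy)phenyl formate (not isolated) | COCOc1c(OC)ccc(OC=O)c1Cl | intermediate
4 | 2-chloro-4-methoxy-3-(methoxymethoxy)phenol | COCOc1c(OC)ccc(O)c1Cl | intermediate
5 | 6-bromo-2-chloro-4-methoxy-3-(methoxymethoxy)phenol | COCOc1c(OC)cc(Br)c(O)c1Cl | intermediate
6 | [6-bromo-2-chloro-4-methoxy-3-(methoxymethoxy)phenoxy]trimethylsilane (not isolated) | COCOc1c(OC)cc(Br)c(O[Si](C)(C)C)c1Cl | intermediate
7 | [3-chloro-5-methoxy-4-(methoxymethoxy)-2-(trimethylsilyloxy)phenyl]lithium (not isolated) | COCOc1c(OC)cc([Li])c(O[Si](C)(C)C)c1Cl | intermediate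
8 | lithium 2-chloro-4-methoxy-3-(methoxymethoxy)-6-(trimethylsilyl)phenoxide (not isolated) | COCOc1c(OC)cc([Si](C)(C)C)c([O-])c1Cl.[Li+] | intermediate
9 | 2-chloro-4-methoxy-3-(methoxymethoxy)-6-(trimethylsilyl)phenyl trifluoromethanesulfonate | COCOc1c(OC)cc([Si](C)(C)C)c(OS(=O)(=O)C(F)(F)F)c1Cl | intermediate
10 | 3-methylbut-2-enal | CC(C)=CC=O | starting material
11 | 3-chloro-5-methoxy-4-(methoxymethoxy)benzyne (C1≡C2, chlorine on C3; not isolated) | COCOC1=C(Cl)C#CC=C1OC | intermediate
12 | 3-chloro-5-methoxy-4-(methoxymethoxy)-2-(2-methylprop-1-en-1-yl)-2H-benzo[b]oxete (racemic, not isolated) | COCOc1c(OC)cc2OC(C=C(C)C)c2c1Cl | intermediate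
13 | 5-chloro-3-methoxy-4-(methoxymethoxy)-6-(3-methylbut-2-en-1-ylidene)cyclohexa-2,4-dien-1-one (exocyclic geometry not fixed, not isolated) | COCOC1=C(Cl)C(=CC=C(C)C)C(=O)C=C1OC | intermediate
14 | 5-chloro-7-methoxy-6-(methoxymethoxy)-2,2-dimethyl-2H-chromene | COCOc1c(OC)cc2OC(C)(C)C=Cc2c1Cl | intermediate
15 | [5-chloro-7-methoxy-6-(methoxymethoxy)-2,2-dimethyl-2H-chromen-8-yl]lithium (not isolated) | COCOc1c(OC)c([Li])c2OC(C)(C)C=Cc2c1Cl | intermediate
16 | 5-chloro-8-iodo-7-methoxy-6-(methoxymethoxy)-2,2-dimethyl-2H-chromene | COCOc1c(OC)c(I)c2OC(C)(C)C=Cc2c1Cl | intermediate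
17 | 1-(phenylsulfonyl)indol-3-ylboronic acid | OB(O)c1cn(S(=O)(=O)c2ccccc2)c2ccccc12 | starting material
18 | 3-[5-chloro-7-methoxy-6-(methoxymethoxy)-2,2-dimethyl-2H-chromen-8-yl]-1-(phenylsulfonyl)-1H-indole (not isolated) | COCOc1c(OC)c(-c3cn(S(=O)(=O)c4ccccc4)c4ccccc34)c2OC(C)(C)C=Cc2c1Cl | intermediate
19 | 3,3'-[7-methoxy-6-(methoxymethoxy)-2,2-dimethyl-2H-chromene-5,8-diyl]bis[1-(phenylsulfonyl)-1H-indole] | COCOc1c(OC)c(-c3cn(S(=O)(=O)c4ccccc4)c4ccccc34)c2OC(C)(C)C=Cc2c1-c1cn(S(=O)(=O)c2ccccc2)c2ccccc12 | intermediate
20 | 3,3'-[7-methoxy-6-(methoxymethoxy)-2,2-dimethyl-2H-chromene-5,8-diyl]bis(1H-indole) | COCOc1c(OC)c(-c3c[nH]c4ccccc34)c2OC(C)(C)C=Cc2c1-c1c[nH]c2ccccc12 | intermediate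
21 | kumbicin C, 5,8-di(1H-indol-3-yl)-7-methoxy-2,2-dimethyl-2H-chromen-6-ol | COc1c(O)c(-c2c[nH]c3ccccc23)c2c(c1-c1c[nH]c3ccccc13)OC(C)(C)C=C2 | target

**Step count and risks**

Total step count: 9. Longest linear sequence: 9 steps (1 → 21); 10 and 17 are bought and enter at steps 5 and 7.

Steps most likely to fail:

1. Step 5. The enal carbonyl may capture the aryne too slowly or unselectively. The aryne could then be lost to ene reaction at the allylic methyl groups, to fluoride-promoted self-condensation of the enal, or to a second aryne adding to the ortho-quinone methide. The fallback sets out from 9 and returns at 14. CsF in DMF (rt → 50 °C) lets aryne 11 take up the far more nucleophilic formamide carbonyl to give the aminal-type adduct 3-chloro-5-methoxy-4-(methoxymethoxy)-N,N-dimethyl-2H-benzo[b]oxet-2-amine F1. Ring opening and aqueous hydrolysis of this adduct should give 2-chloro-6-hydroxy-4-methoxy-3-(methoxymethoxy)benzaldehyde F2. Addition of 2-methylprop-1-enylmagnesium bromide (2.5 equiv, THF, 0 °C) should give racemic 3-chloro-2-(1-hydroxy-3-methylbut-2-en-1-yl)-5-methoxy-4-(methoxymethoxy)phenol F3. Warming this alcohol with catalytic PPTS in toluene (80 °C) expels water to the same ortho-quinone methide 13, which closes to 14.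

2. Step 7. Oxidative addition into the hindered C5–Cl bond may lag behind protodeboronation of 17, so that the reaction stalls after the first coupling. The fallback sets out from 16 and returns at 19. Coupling of 16 with 17 (1.1 equiv) under Pd(PPh3)4, Na2CO3, DME/H2O, 80 °C should touch only the C8–I bond and give chloride 18, now isolated. Purchased 3-iodo-1-(phenylsulfonyl)indole is converted with t-BuLi (THF, −100 °C) into 3-lithio-1-(phenylsulfonyl)-1H-indole F4, and with ZnCl2 into chloro[1-(phenylsulfonyl)-1H-indol-3-yl]zinc F5. Negishi coupling of this zinc reagent with 18 (Pd2(dba)3, XPhos, THF, 65 °C) should give 19.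

3. Step 6. n-BuLi may add across the styrene-like C3=C4 bond, or metalation at C8 may stay incomplete. The fallback sets out from 14 and returns at 16 directly. It uses electrophilic aromatic iodination with N-iodosuccinimide and catalytic CF3CO2H in MeCN at 0 °C, which attacks the only aromatic C–H, activated by two ortho oxygen substituents. No new compound arises.

Further compounds
F1 | step 5 | 3-chloro-5-methoxy-4-(methoxymethoxy)-N,N-dimethyl-2H-benzo[b]oxet-2-amine (racemic, not isolated) | COCOc1c(OC)cc2OC(N(C)C)c2c1Cl
F2 | step 5 | 2-chloro-6-hydroxy-4-methoxy-3-(methoxymethoxy)benzaldehyde | COCOc1c(OC)cc(O)c(C=O)c1Cl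
F3 | step 5 | 3-chloro-2-(1-hydroxy-3-methylbut-2-en-1-yl)-5-methoxy-4-(methoxymethoxy)phenol (racemic) | COCOc1c(OC)cc(O)c(C(O)C=C(C)C)c1Cl
F0 | step 6 | none | none
F4 | step 7 | 3-lithio-1-(phenylsulfonyl)-1H-indole | [Li]c1cn(S(=O)(=O)c2ccccc2)c2ccccc12
F5 | step 7 | chloro[1-(phenylsulfonyl)-1H-indol-3-yl]zinc | Cl[Zn]c1cn(S(=O)(=O)c2ccccc2)c2ccccc12
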